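The chroman ring is built around the O1–C2 bond of the dihydropyran ring: its quaternary, gem-dimethyl carbon C2 starts as an ionisable tertiary carbinol carbon outside a 2,3-dihydrobenzofuran ring. In the key step acid ionises this carbinol, the ring oxygen bridges the cation and bromide opens the bridged oxonium ion at the ring CH, so that O1 shifts onto the quaternary carbon and the five-membered ring grows into the six-membered one (C8a–O1–C2–C3–C4–C4a). The precursor, a 2-(2-hydroxypropan-2-yl)dihydrobenzofuran, comes from C-prenylated phloroacetophenone by epoxidation and 5-exo closure. Debromination, Claisen–Schmidt condensation with a prenylated benzaldehyde and chemoselective enone hydrogenation finish the dihydrochalcone.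

Key step: step 3

Remark on the chemistry: the target has no stereocentre and is achiral, so no asymmetric step is needed; the stereocentres that appear in compounds 4–8 and 14 are carried as racemates and are removed on the way.

Step 1
Reactants: 1 phloroacetophenone (1-(2,4,6-trihydroxyphenyl)ethan-1-one); 2 prenyl bromide (1-bromo-3-methylbut-2-ene)
Product: 3 mono-C-prenylphloroacetophenone (1-[2,4,6-trihydroxy-3-(3-methylbut-2-en-1-yl)phenyl]ethan-1-one)
Conditions: prenyl bromide (1.0 equiv), 10% aq. KOH, 0 °C → rt
Reagents that add atoms: prenyl bromide (compound 2), CC(C)=CCBr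
Why: Base-mediated C-alkylation of the ambident phloroglucinolate (SN2 on the allylic bromide in water, where hydrogen bonding shields the oxygens) should place one prenyl group on a ring carbon, and because the two free ring positions of 1 are equivalent only one mono-C-prenyl isomer can form.

Step 2
Reactants: 3 mono-C-prenylphloroacetophenone
Product: 5 dihydrobenzofuran carbinol (1-[4,6-dihydroxy-2-(2-hydroxypropan-2-yl)-2,3-dihydro-1-benzofuran-5-yl]ethan-1-one; racemic), via prenyl epoxide 4 (not isolated)
Conditions: mCPBA, NaHCO3, EtOAc, 0 °C; then K2CO3, MeOH, rt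
Reagents that add atoms: mCPBA (3-chloroperoxybenzoic acid), OOC(=O)c1cccc(Cl)c1
Why: Prilezhaev epoxidation of the electron-rich trisubstituted alkene is followed by base-mediated 5-exo-tet opening of the epoxide at its secondary carbon by the phenoxide para to the acetyl group, the most acidic and non-chelated oxygen, which fixes the ring oxygen para to the ketone; the new stereocentre arises as a racemate and is removed in step 4.

Step 3
Reactants: 5 dihydrobenzofuran carbinol
Product: 8 bromochroman (1-(3-bromo-5,7-dihydroxy-2,2-dimethyl-3,4-dihydro-2H-chromen-6-yl)ethan-1-one; racemic), via tertiary bromide 6 (not isolated), via bridged oxonium ion 7 (not isolated)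
Conditions: HBr (33% in AcOH, 3 equiv), ZnBr2 (10 mol%), CH2Cl2 (0.02 M), 0 °C → rt
Reagents that add atoms: hydrogen bromide, Br
Why: Acid ionises the tertiary carbinol of 5 (SN1), and the ring oxygen O1 bridges the cation as an aryl-substituted oxonium ion spanning C2 of the dihydrofuran and the CMe2 carbon; bromide opens this ion at the secondary ring carbon, so that O1 has moved 1,2 onto the quaternary carbon and the five-membered ring has become the dihydropyran ring C8a–O1–C2–C3–C4–C4a. The closest known reaction type is the neighbouring-group ring expansion of 2-(1-hydroxyalkyl)- and 2-(1-haloalkyl)-2,3-dihydrobenzofurans and tetrahydrofurans to 3-substituted chromans and tetrahydropyrans through bicyclic oxonium ions, the oxygen counterpart of the prolinol-to-piperidine expansion. The six-membered ring is not closed from a chain: it arises by three-membered bridging of O1 to the cationic carbon and rupture of the old O1–CH bond, so O1 never leaves the arene and the regiochemistry set in step 2 is kept. The one new stereocentre, C3–Br, forms as a racemate (anti opening of the bridged ion in racemic material) and is erased in step 4. The selectivity needed is bromide attack at the secondary rather than the tertiary carbon: capture at the tertiary carbon gives bromide 6, which should re-ionise under ZnBr2/HBr, whereas the secondary bromide in the less strained six-membered ring with a tertiary aryl ether should be the thermodynamic sink. Proton loss to the isopropenyl compound is reversed by HBr addition, and high dilution suppresses intermolecular alkylation of the free aromatic position.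

Step 4
Reactants: 8 bromochroman
Product: 9 chroman ketone (1-(5,7-dihydroxy-2,2-dimethyl-3,4-dihydro-2H-chromen-6-yl)ethan-1-one)
Conditions: Bu3SnH (1.5 equiv), AIBN (cat.), PhMe, 80 °C
Reagents that add atoms: none
Why: Radical-chain dehalogenation (tin hydride reduction): bromine abstraction gives the secondary C3 radical, which at this hydride concentration should take a hydrogen atom faster than it can lose the β-aryloxy group, leaving the C3 methylene and erasing the stereocentre.

Step 5
Reactants: 9 chroman ketone
Product: 10 bis-MOM chroman ketone (1-[5,7-bis(methoxymethoxy)-2,2-dimethyl-3,4-dihydro-2H-chromen-6-yl]ethan-1-one)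
Conditions: NaH (2.2 equiv), MOMCl (2.2 equiv), DMF, 0 °C → rt
Reagents that add atoms: chloromethyl methyl ether (MOMCl), COCCl
Why: Williamson-type O-alkylation of both sodium phenoxides masks the two hydroxyls ortho to the ketone, so that the later chalcone cannot close to a flavanone and the enolate is not deactivated by phenoxide charges.

Step 6
Reactants: 11 4-hydroxybenzaldehyde; 2 prenyl bromide
Product: 12 prenylated aldehyde (4-hydroxy-3-(3-methylbut-2-en-1-yl)benzaldehyde)
Conditions: prenyl bromide, 10% aq. KOH, rt
Reagents that add atoms: prenyl bromide (compound 2), CC(C)=CCBr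
Why: ortho-C-alkylation of the phenoxide in water (the para position is blocked by the formyl group) should give the 3-prenyl phenol next to O-alkylated material that is separated.

Step 7
Reactants: 12 prenylated aldehyde
Product: 13 MOM-protected aldehyde (4-(methoxymethoxy)-3-(3-methylbut-2-en-1-yl)benzaldehyde)
Conditions: NaH, MOMCl, THF, 0 °C → rt
Reagents that add atoms: chloromethyl methyl ether (MOMCl), COCCl
Why: Williamson-type O-alkylation of the phenoxide gives the MOM acetal, which keeps the aldehyde electrophilic under the basic condensation conditions of step 8.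

Step 8
Reactants: 10 bis-MOM chroman ketone; 13 MOM-protected aldehyde
Product: 15 protected chalcone ((2E)-1-[5,7-bis(methoxymethoxy)-2,2-dimethyl-3,4-dihydro-2H-chromen-6-yl]-3-[4-(methoxymethoxy)-3-(3-methylbut-2-en-1-yl)phenyl]prop-2-en-1-one), via aldol adduct 14 (not isolated)
Conditions: KOH (50% aq.), EtOH, rt
Reagents that add atoms: none
Why: Claisen–Schmidt condensation: the methyl ketone enolate adds to the non-enolisable aldehyde and the aldol adduct loses water by E1cB elimination to the conjugated, thermodynamically favoured E-enone.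

Step 9
Reactants: 15 protected chalcone
Product: 16 protected dihydrochalcone (1-[5,7-bis(methoxymethoxy)-2,2-dimethyl-3,4-dihydro-2H-chromen-6-yl]-3-[4-(methoxymethoxy)-3-(3-methylbut-2-en-1-yl)phenyl]propan-1-one)
Conditions: H2 (1 atm), RhCl(PPh3)3 (5 mol%), PhH/EtOH 1:1, rt
Reagents that add atoms: none
Why: Homogeneous hydrogenation with the bulky Rh(I) phosphine catalyst should saturate the disubstituted conjugated C=C while the trisubstituted prenyl alkene, the aryl ketone and the acetals are left untouched (steric chemoselectivity).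

Step 10
Reactants: 16 protected dihydrochalcone
Product: 17 target (1-(5,7-dihydroxy-2,2-dimethyl-3,4-dihydro-2H-chromen-6-yl)-3-[4-hydroxy-3-(3-methylbut-2-en-1-yl)phenyl]propan-1-one)
Conditions: 3 M aq. HCl, MeOH, 40 °C
Reagents that add atoms: none
Why: Acid-catalysed cleavage of the three MOM acetals (transacetalisation to dimethoxymethane) under mild conditions should free the phenols without acid-induced cyclisation or hydration of the B-ring prenyl group, giving the target.

Compound list
1 | phloroacetophenone (1-(2,4,6-trihydroxyphenyl)ethan-1-one) | CC(=O)c1c(O)cc(O)cc1O | starting material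
2 | prenyl bromide (1-bromo-3-methylbut-2-ene) | CC(C)=CCBr | starting material
3 | mono-C-prenylphloroacetophenone (1-[2,4,6-trihydroxy-3-(3-methylbut-2-en-1-yl)phenyl]ethan-1-one) | CC(=O)c1c(O)cc(O)c(CC=C(C)C)c1O | intermediate
4 | prenyl epoxide (1-{3-[(3,3-dimethyloxiran-2-yl)methyl]-2,4,6-trihydroxyphenyl}ethan-1-one; racemic; not isolated) | CC(=O)c1c(O)cc(O)c(CC2OC2(C)C)c1O | intermediate
5 | dihydrobenzofuran carbinol (1-[4,6-dihydroxy-2-(2-hydroxypropan-2-yl)-2,3-dihydro-1-benzofuran-5-yl]ethan-1-one; racemic) | CC(=O)c1c(O)cc2OC(C(C)(C)O)Cc2c1O | intermediate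
6 | tertiary bromide (1-[2-(2-bromopropan-2-yl)-4,6-dihydroxy-2,3-dihydro-1-benzofuran-5-yl]ethan-1-one; racemic; not isolated) | CC(=O)c1c(O)cc2OC(C(C)(C)Br)Cc2c1O | intermediate
7 | bridged oxonium ion (as 6 but with O1 bonded to the CMe2 carbon in place of bromine, giving a three-membered ring O1–C2–CMe2 fused to the dihydrofuran; bromide counter-ion; not isolated) | CC(=O)c1c(O)cc2c(c1O)CC1[O+]2C1(C)C.[Br-] | intermediate
8 | bromochroman (1-(3-bromo-5,7-dihydroxy-2,2-dimethyl-3,4-dihydro-2H-chromen-6-yl)ethan-1-one; racemic) | CC(=O)c1c(O)cc2OC(C)(C)C(Br)Cc2c1O | intermediate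
9 | chroman ketone (1-(5,7-dihydroxy-2,2-dimethyl-3,4-dihydro-2H-chromen-6-yl)ethan-1-one) | CC(=O)c1c(O)cc2OC(C)(C)CCc2c1O | intermediate
10 | bis-MOM chroman ketone (1-[5,7-bis(methoxymethoxy)-2,2-dimethyl-3,4-dihydro-2H-chromen-6-yl]ethan-1-one) | CC(=O)c1c(OCOC)cc2OC(C)(C)CCc2c1OCOC | intermediate
11 | 4-hydroxybenzaldehyde | O=Cc1ccc(O)cc1 | starting material
12 | prenylated aldehyde (4-hydroxy-3-(3-methylbut-2-en-1-yl)benzaldehyde) | CC(C)=CCc1cc(C=O)ccc1O | intermediate
13 | MOM-protected aldehyde (4-(methoxymethoxy)-3-(3-methylbut-2-en-1-yl)benzaldehyde) | CC(C)=CCc1cc(C=O)ccc1OCOC | intermediate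
14 | aldol adduct (1-[5,7-bis(methoxymethoxy)-2,2-dimethyl-3,4-dihydro-2H-chromen-6-yl]-3-hydroxy-3-[4-(methoxymethoxy)-3-(3-methylbut-2-en-1-yl)phenyl]propan-1-one; racemic; not isolated) | CC(C)=CCc1cc(C(O)CC(=O)c2c(OCOC)cc3OC(C)(C)CCc3c2OCOC)ccc1OCOC | intermediate
15 | protected chalcone ((2E)-1-[5,7-bis(methoxymethoxy)-2,2-dimethyl-3,4-dihydro-2H-chromen-6-yl]-3-[4-(methoxymethoxy)-3-(3-methylbut-2-en-1-yl)phenyl]prop-2-en-1-one) | CC(C)=CCc1cc(/C=C/C(=O)c2c(OCOC)cc3OC(C)(C)CCc3c2OCOC)ccc1OCOC | intermediate
16 | protected dihydrochalcone (1-[5,7-bis(methoxymethoxy)-2,2-dimethyl-3,4-dihydro-2H-chromen-6-yl]-3-[4-(methoxymethoxy)-3-(3-methylbut-2-en-1-yl)phenyl]propan-1-one) | CC(C)=CCc1cc(CCC(=O)c2c(OCOC)cc3OC(C)(C)CCc3c2OCOC)ccc1OCOC | intermediate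
17 | target (1-(5,7-dihydroxy-2,2-dimethyl-3,4-dihydro-2H-chromen-6-yl)-3-[4-hydroxy-3-(3-methylbut-2-en-1-yl)phenyl]propan-1-one) | CC(C)=CCc1cc(CCC(=O)c2c(O)cc3c(c2O)CCC(C)(C)O3)ccc1O | target

Total step count: 10 steps.
Longest linear sequence: 8 steps (steps 1, 2, 3, 4, 5, 8, 9, 10).

Steps most likely to fail

1. Step 3 (key step). The cation may drain by proton loss or a 1,2-hydride shift (towards isopropenyl and isopropylbenzofuran products), and bromide may keep returning to the tertiary carbon, so that the oxygen shift does not turn over. The fallback makes the same ring by contraction of a seven-membered ring, where bromide has to open the bridged oxonium ion at a primary carbon. It sets out from 1 and comes back at 9. C-Allylation of 1 (allyl bromide, 10% aq. KOH) would give 1-[2,4,6-trihydroxy-3-(prop-2-en-1-yl)phenyl]ethan-1-one F1. Alkylation of its most acidic, non-chelated hydroxyl para to the ketone (3-chloro-2-methylprop-1-ene, K2CO3, acetone) would give 1-{2,6-dihydroxy-4-[(2-methylprop-2-en-1-yl)oxy]-3-(prop-2-en-1-yl)phenyl}ethan-1-one F2. Ring-closing metathesis (2nd-generation Ru–NHC benzylidene catalyst, CH2Cl2, 40 °C) would close 1-(6,8-dihydroxy-3-methyl-2,5-dihydro-1-benzoxepin-7-yl)ethan-1-one F3. HBr in AcOH would protonate the ring alkene to the tertiary C3 cation, O1 would bridge it, and bromide would open the ion at the CH2 group, contracting the oxepine to racemic 1-[2-(bromomethyl)-5,7-dihydroxy-2-methyl-3,4-dihydro-2H-chromen-6-yl]ethan-1-one F4. Bu3SnH/AIBN would then reduce the primary bromide to 9.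

2. Step 2. Site selectivity of the epoxide opening may be poor: the phenoxide ortho to the ketone can close in competition with the para one, 6-endo opening can compete with 5-exo, and the peracid may attack the electron-rich ring. The fallback masks the two hydroxyls ortho to the ketone so that only the para hydroxyl can close. It sets out from 3 and comes back at 5. Peracetylation (Ac2O, pyridine) would give 2-acetyl-4-(3-methylbut-2-en-1-yl)benzene-1,3,5-triyl triacetate F5. Lipase-mediated alcoholysis (porcine pancreatic lipase, n-BuOH, THF), which should spare acetates ortho to a ring carbonyl, would give 2-acetyl-5-hydroxy-4-(3-methylbut-2-en-1-yl)-1,3-phenylene diacetate F6. Epoxidation (mCPBA, NaHCO3, CH2Cl2) would give racemic 2-acetyl-4-[(3,3-dimethyloxiran-2-yl)methyl]-5-hydroxy-1,3-phenylene diacetate F7. DBU in CH2Cl2 would close it 5-exo through the only free phenol to racemic 5-acetyl-2-(2-hydroxypropan-2-yl)-2,3-dihydro-1-benzofuran-4,6-diyl diacetate F8. Methanolysis (K2CO3, MeOH) would then give 5.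

3. Step 4. The C3 radical may fragment with loss of the aryloxyl radical (ring opening back to the prenylphenol), and the free phenols may slow the radical chain. The fallback avoids radicals; it sets out from 8 and comes back at 9. E2 elimination of HBr (DBU, PhMe, 100 °C) would give 1-(5,7-dihydroxy-2,2-dimethyl-2H-chromen-6-yl)ethan-1-one F9. Hydrogenation of this chromene (H2, Pd/C, EtOAc), which is possible at this stage because no prenyl group is present yet, would give 9.

Further compounds
F1 | step 3 | 1-[2,4,6-trihydroxy-3-(prop-2-en-1-yl)phenyl]ethan-1-one | CC(=O)c1c(O)cc(O)c(CC=C)c1O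
F2 | step 3 | 1-{2,6-dihydroxy-4-[(2-methylprop-2-en-1-yl)oxy]-3-(prop-2-en-1-yl)phenyl}ethan-1-one | CC(=O)c1c(O)cc(OCC(C)=C)c(CC=C)c1O
F3 | step 3 | 1-(6,8-dihydroxy-3-methyl-2,5-dihydro-1-benzoxepin-7-yl)ethan-1-one | CC(=O)c1c(O)cc2OCC(C)=CCc2c1O
F4 | step 3 | 1-[2-(bromomethyl)-5,7-dihydroxy-2-methyl-3,4-dihydro-2H-chromen-6-yl]ethan-1-one (racemic) | CC(=O)c1c(O)cc2OC(C)(CBr)CCc2c1O
F5 | step 2 | 2-acetyl-4-(3-methylbut-2-en-1-yl)benzene-1,3,5-triyl triacetate | CC(=O)c1c(OC(C)=O)cc(OC(C)=O)c(CC=C(C)C)c1OC(C)=O
F6 | step 2 | 2-acetyl-5-hydroxy-4-(3-methylbut-2-en-1-yl)-1,3-phenylene diacetate | CC(=O)c1c(OC(C)=O)cc(O)c(CC=C(C)C)c1OC(C)=O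
F7 | step 2 | 2-acetyl-4-[(3,3-dimethyloxiran-2-yl)methyl]-5-hydroxy-1,3-phenylene diacetate (racemic) | CC(=O)c1c(OC(C)=O)cc(O)c(CC2OC2(C)C)c1OC(C)=O
F8 | step 2 | 5-acetyl-2-(2-hydroxypropan-2-yl)-2,3-dihydro-1-benzofuran-4,6-diyl diacetate (racemic) | CC(=O)c1c(OC(C)=O)cc2OC(C(C)(C)O)Cc2c1OC(C)=O
F9 | step 4 | 1-(5,7-dihydroxy-2,2-dimethyl-2H-chromen-6-yl)ethan-1-one | CC(=O)c1c(O)cc2OC(C)(C)C=Cc2c1O
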